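## Analysis of the target

The target 20 is a 5,6,7,8-tetrahydroquinoline 1-oxide. Ring A is a pyridine N-oxide in which every carbon is substituted (2-methyl, 3-methoxy, 4-methoxy and the fusion carbons C4a and C8a), and ring B is the saturated carbocycle C5–C8. The only stereocentre is C5 (R), which carries the 5-phenylpentyl chain and lies between the methylene C6 and the fusion carbon C4a, peri to the 4-methoxy group. There is no second stereocentre to relay from, so the absolute configuration must come from a reagent or catalyst. The sensitive groups are the N-oxide (reducible, so it must follow any hydrogenation), the 4-methoxy group of the N-oxide (open to nucleophilic displacement) and the phenyl ring of the chain (it rules out strongly electrophilic chemistry late in the route). The difficulty is to assemble a pentasubstituted, oxygen-rich pyridine with full positional control and to set beside it a stereocentre whose two ring arms are sterically alike. The strategy reads ring A at the oxidation level of a 4-pyranone, that is, of the chain C8a(=O)–C4a–C4(=O)–C3(OMe)–C2(=O)–CH3, so that C8a is a ring-B ketone and C4a its α-carbon. C5 is then the β-carbon of an enal attacked by the central carbon of an acetoacetate, and C8 and C7 are joined by aldol condensation of the acetoacetate methyl group on the enal carbonyl. The ester of the acetoacetate is not kept as C4, because a tert-butyl ester flanked by an enolisable ketone is a poor acceptor for the carbon nucleophile that would have to bring C3 and C2. It serves only to activate C4a for the conjugate addition and is then removed, and C4 arrives with a methoxyacetyl unit.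

## Retrosynthetic reasoning

**N–O bond (20 to 19).** The N-oxide is cut first. It would not survive the hydrogenation that ring B needs and it activates the 4-methoxy group towards displacement, so it is formed last. The forward step only has to oxidise an electron-rich pyridine nitrogen in the presence of a phenyl ring and two aryl ethers.

**Both C–N bonds of ring A and the O–CH3 bond at C4 (19 to 18 to 17).** Nitrogen is exchanged for oxygen, which leads through the 4-methoxypyrylium salt 18 to the 4-pyranone 17. A 4-pyranone is the cyclic form of a 1,3,5-triketone, so every substituent of ring A is placed by carbonyl chemistry with no positional ambiguity. Methylating the pyranone oxygen before nitrogen is brought in avoids the N- versus O-alkylation problem of a 4-pyridone. The forward step needs O-methylation of the carbonyl oxygen and then attack of the nitrogen nucleophile at an α-position (C2 or C8a), not at C4. Nitrogen is introduced in its simplest form and oxidised afterwards, because an N-hydroxy nucleophile can also close through its oxygen after ring opening.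

**The two C–H bonds at C7 and C8 (17 to 16).** The saturated ring is traced back to the C7=C8 alkene. The alkene is kept through the whole construction of ring A because it makes C8 vinylic: the ring-B ketone can then enolise only towards C4a, and the later diketone only towards C3. The forward step has to reduce a disubstituted conjugated alkene without touching the pyranone or the phenyl ring.

**O1–C2 and C3–C2 (16 to 15 to 13 and 14).** The pyranone is opened to the triketone 15, and the C3–C2 bond is cut to the β-diketone 13 and the acetyl donor 14. The forward reaction needs the terminal carbanion of the diketone dianion to form at C3 and to be acylated on carbon.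

**C4a–C4 (13 to 9 and 12; 12 to 10 and 11).** The methoxyacetyl group is removed from C4a, leaving the enone 9 and the acyl donor 12, which comes from 10 and 11 in one step. Cutting here uses the one position that the α′-enolate of 9 offers. The forward step needs kinetic α′-deprotonation and C-acylation without loss of enolate to proton transfer; an N-methoxy-N-methylamide and a second equivalent of base provide for this.

**C4a–CO2tBu (9 to 8).** The ester is put back on C4a. It is what makes the acetoacetate acidic enough for the amine-catalysed addition, and it leaves as two gases.

**C4a–C5 and C7=C8 (8 to 7 to 6 to 4 and 5).** This is the key disconnection. Ring B is cut at the bond between the stereocentre and C4a and at the alkene, giving the enal 4 and the keto ester 5. Both ring-forming bonds and the stereocentre are made in one operation from two achiral pieces, and the amine catalyst has to choose one face of the enal.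

**C2=C3 of the enal, and the alcohol oxidation level (4 to 2 and 3; 2 to 1).** The enal is cut at its double bond to the aldehyde 2 and the two-carbon ylide 3, and 2 is traced to the alcohol 1. Both forward steps are routine, so the risk of the route sits in the key step.

## Alternatives that were turned down

**Alternative 1: intramolecular oxazole–alkene cycloaddition.** The disconnection cuts C8a–C4a and C3–C4 at once, so that ring A and ring B both come from one [4+2] reaction. In the forward direction the 5-ethoxyoxazole A2 is heated; the oxazole adds across its C2 and C5 to the tethered vinyl group, and the oxygen-bridged adduct aromatises with loss of its ethoxy group to the 3-hydroxypyridine A1.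

- For it: two rings form in one reagent-free step, and the tether fixes the positions on the pyridine. On convergence of ring formation it is stronger than the chosen route, which needs four steps for ring A.
- Against it: the step does not create C5. The stereocentre must already be in A2, as an isolated carbon between a vinyl group and two alkyl chains, and needs its own asymmetric synthesis.
- Against it: A1 has hydrogen at C4. The usual way to put oxygen there, nitration of the N-oxide and displacement of the nitro group by an alkoxide, would also nitrate the phenyl ring of the chain, and C4 is hindered by the peri substituent.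
- Against it: an unactivated terminal alkene needs high temperature.
- In its place the chosen route has C4 as a carbonyl carbon from the start and makes C5 in the ring-forming step.

**Alternative 2: desymmetrising ring-closing metathesis.** The disconnection cuts C7=C8 and places two identical allyl groups on C5. In the forward direction the triene A4 is treated with the chiral molybdenum alkylidene A5, which joins one of the two enantiotopic allyl arms to the vinyl group on C8a and gives the dihydroquinoline A3 with C5 set.

- For it: ring A is complete before the stereocentre is made, so no carbonyl condensations follow the asymmetric step, and the remaining allyl group is a handle for the chain. On the point that nothing basic touches the molecule after the stereocentre exists, it is stronger.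
- Against it: A4 is a pentasubstituted pyridine with two different unsaturated carbon groups on adjacent carbons and needs a long preparation.
- Against it: A5 is air- and moisture-sensitive, and the basic pyridine nitrogen next to the reacting vinyl group can bind the metal.
- Against it: the catalyst must distinguish two small allyl arms at a tertiary C–H carbon, and that doubly activated C–H invites alkene migration.
- Against it: cross-metathesis and hydrogenation are still needed to build the chain.
- In its place the chosen route uses an air-stable amine catalyst and two small fragments, and forms the stereocentre in step 3.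

**Alternative 3: iridium-catalysed allylic alkylation.** The disconnection cuts C5–C6. In the forward direction the allylic carbonate A7 is treated with A8, a chiral phosphoramidite and base; the bis(sulfonyl) carbanion attacks the aryl-bearing end of the allyl–iridium intermediate and gives A6, with ring B closed and a vinyl group on C5.

- For it: branched-selective iridium allylic substitution with stabilised carbon nucleophiles has broader precedent for high enantioselectivity than iminium catalysis with an aliphatic enal. On expected selectivity it is at least as strong as the chosen key step.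
- Against it: the aryl carbon at the reacting terminus has substituents on both ortho positions, a pattern that lowers rate and selectivity in such reactions.
- Against it: two sulfonyl groups end up on C6 next to the new stereocentre and must be removed reductively.
- Against it: the vinyl group has to be extended to the chain and hydrogenated, and A7 again needs a pentasubstituted pyridine with two different carbon chains.
- In its place the chosen route puts every carbon of its fragments into the target except the ester, which leaves as gases, and needs no auxiliary group beyond it.

Key step: step 3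

Remark: the sense of induction in step 3 is assigned from the accepted shielding model of diarylprolinol silyl ether iminium ions. The configuration of 9 should be confirmed before material is carried on; both enantiomers of the catalyst are available.

## Route

Step 1
Reactants: 1 6-phenylhexan-1-ol
Product: 2 6-phenylhexanal
Conditions: 2,2,6,6-tetramethylpiperidin-1-oxyl (TEMPO, 10 mol%), PhI(OAc)2 (1.1 equiv), CH2Cl2, rt
Reagents that add atoms: none
Why: Oxoammonium (TEMPO-type) oxidation of a primary alcohol stops at the aldehyde under these non-aqueous conditions, and nothing else in 1 is oxidisable.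

Step 2
Reactants: 2 6-phenylhexanal; 3 (triphenylphosphoranylidene)acetaldehyde
Product: 4 (E)-8-phenyloct-2-enal
Conditions: 3 (1.05 equiv), toluene, 80 °C
Reagents that add atoms: none
Why: Wittig olefination with a carbonyl-stabilised ylide should give the E-alkene; the ylide is kept near one equivalent because the product enal is itself a (less reactive) substrate for a second homologation.

Step 3
Reactants: 4 (E)-8-phenyloct-2-enal; 5 tert-butyl acetoacetate
Product: 8 tert-butyl (6R)-2-oxo-6-(5-phenylpentyl)cyclohex-3-ene-1-carboxylate, via Michael adduct 6 (not isolated), via aldol adduct 7 (not isolated)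
Conditions: 5 (1.2 equiv), (S)-2-[diphenyl(trimethylsilyloxy)methyl]pyrrolidine (10 mol%), PhCO2H (10 mol%), toluene, rt; then TsOH·H2O (10 mol%), rt → 40 °C
Reagents that add atoms: none
Why: The secondary amine condenses with 4 to an E-configured, s-trans iminium ion, one face of which is covered by the diphenyl(trimethylsilyloxy)methyl group; the enol of 5 adds through its central carbon to the open Re face of C3 of the enal, which forms the C4a–C5 bond and should set C5 as R, and hydrolysis of the resulting enamine releases the catalyst and gives 6. The methyl ketone of 6 then closes ring B on the aldehyde in a 6-(enolendo)-exo-trig aldol addition to 7, and acid-catalysed dehydration gives the conjugated C7=C8 enone 8. The closure has no positional choice, because attack from the doubly activated carbon would give a four-membered ring. The closest known reaction type is the amine-catalysed Michael–aldol condensation of β-keto esters with enals to 5-substituted cyclohexenones, a Robinson-type annulation under iminium control. The step needs 1,4- rather than 1,2-addition and C- rather than O-attack of the donor, which the soft stabilised enol and the iminium activation favour, and it needs enantioface selection, which comes only from the catalyst. It also needs ring closure to outrun the reverse Michael reaction, which is why the acid is added as soon as 4 is consumed. The ester-bearing carbon of 8 is epimerisable and left uncontrolled, since the ester is removed in step 4; any tert-butyl ester cleaved by the acid here simply enters step 4 early.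

Step 4
Reactants: 8 tert-butyl (6R)-2-oxo-6-(5-phenylpentyl)cyclohex-3-ene-1-carboxylate
Product: 9 (5R)-5-(5-phenylpentyl)cyclohex-2-en-1-one
Conditions: TsOH·H2O (20 mol%), toluene, 80 °C
Reagents that add atoms: none
Why: Acid-catalysed cleavage of the tert-butyl ester gives a β-keto acid that decarboxylates at this temperature; C5 is not α to the carbonyl group and cannot epimerise, and the enone stays conjugated.

Step 5
Reactants: 10 methoxyacetyl chloride; 11 N,O-dimethylhydroxylamine hydrochloride
Product: 12 N,2-dimethoxy-N-methylacetamide
Conditions: Et3N (2.2 equiv), CH2Cl2, 0 °C → rt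
Reagents that add atoms: none
Why: Amide formation from an acid chloride and an amine; the N-methoxy-N-methylamide is chosen because its adducts with enolates are held as lithium chelates and do not react a second time.

Step 6
Reactants: 9 (5R)-5-(5-phenylpentyl)cyclohex-2-en-1-one; 12 N,2-dimethoxy-N-methylacetamide
Product: 13 (5R)-6-(2-methoxyacetyl)-5-(5-phenylpentyl)cyclohex-2-en-1-one
Conditions: LiN(SiMe3)2 (2.2 equiv), THF, −78 °C; then 12 (1.2 equiv), −78 → 0 °C; aq. NH4Cl
Reagents that add atoms: none
Why: Kinetic deprotonation of a cyclohex-2-enone by a lithium amide takes place at the α′ carbon (C4a of the target), C8 being vinylic, and the cross-conjugated enolate is C-acylated by the amide in a Claisen-type acylation. The second equivalent of base takes up the acidic proton of the β-diketone as it forms, so no enolate is lost to proton transfer; C5 is untouched and the new centre is epimerisable and largely enolised.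

Step 7
Reactants: 13 (5R)-6-(2-methoxyacetyl)-5-(5-phenylpentyl)cyclohex-2-en-1-one; 14 N-methoxy-N-methylacetamide
Product: 16 (5R)-3-methoxy-2-methyl-5-(5-phenylpentyl)-5,6-dihydro-4H-chromen-4-one, via triketone 15 (not isolated)
Conditions: LiN(iPr)2 (2.3 equiv), THF, −78 → −30 °C; then 14 (1.2 equiv), −78 → 0 °C; aq. HCl; then CF3CO2H, CH2Cl2, rt
Reagents that add atoms: none
Why: Two equivalents of lithium amide convert the β-diketone into its 1,3-dianion, which reacts at the more basic terminal carbon C3 (the only sp3 α-carbon left, since C8 is vinylic) with the acetyl donor. The resulting 1,3,5-triketone 15 cyclodehydrates in acid to the 4-pyranone, the classical triketone route to γ-pyrones.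

Step 8
Reactants: 16 (5R)-3-methoxy-2-methyl-5-(5-phenylpentyl)-5,6-dihydro-4H-chromen-4-one
Product: 17 (5R)-3-methoxy-2-methyl-5-(5-phenylpentyl)-5,6,7,8-tetrahydro-4H-chromen-4-one
Conditions: H2 (1 atm), 10% Pd/C, EtOAc, rt
Reagents that add atoms: none
Why: Heterogeneous hydrogenation should reduce the disubstituted conjugated C7=C8 alkene much faster than the tetrasubstituted, vinylogous-ester double bonds of the pyranone or the phenyl ring; C5 is not involved.

Step 9
Reactants: 17 (5R)-3-methoxy-2-methyl-5-(5-phenylpentyl)-5,6,7,8-tetrahydro-4H-chromen-4-one
Product: 19 (5R)-3,4-dimethoxy-2-methyl-5-(5-phenylpentyl)-5,6,7,8-tetrahydroquinoline, via pyrylium triflate 18 (not isolated)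
Conditions: MeOSO2CF3 (1.2 equiv), CH2Cl2, 0 °C → rt; concentrate; NH3 (7 M in MeOH), 0 °C → rt
Reagents that add atoms: methyl trifluoromethanesulfonate, COS(=O)(=O)C(F)(F)F; ammonia, N
Why: The carbonyl oxygen of a 4-pyranone is its nucleophilic site and is methylated to the 4-methoxypyrylium salt 18; ammonia then adds at an α-position (C2 or C8a), the ring opens and recloses on nitrogen with loss of water (pyrylium-to-pyridine exchange). The hindered, donor-substituted C4 is the less electrophilic site, and C5 is attached to a β-position of the cation and carries no acidic hydrogen.

Step 10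
Reactants: 19 (5R)-3,4-dimethoxy-2-methyl-5-(5-phenylpentyl)-5,6,7,8-tetrahydroquinoline
Product: 20 (5R)-3,4-dimethoxy-2-methyl-5-(5-phenylpentyl)-5,6,7,8-tetrahydroquinoline 1-oxide
Conditions: 3-chloroperoxybenzoic acid (1.2 equiv), CH2Cl2, 0 °C → rt
Reagents that add atoms: 3-chloroperoxybenzoic acid, OOC(=O)c1cccc(Cl)c1
Why: Electrophilic N-oxidation of a pyridine by a peracid; the electron-rich ring keeps the nitrogen nucleophilic despite its two flanking alkyl groups, and no other group in 19 reacts with the peracid at this temperature.

## Compound list

1 | 6-phenylhexan-1-ol | OCCCCCCc1ccccc1 | starting material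
2 | 6-phenylhexanal | O=CCCCCCc1ccccc1 | intermediate
3 | (triphenylphosphoranylidene)acetaldehyde | O=CC=P(c1ccccc1)(c1ccccc1)c1ccccc1 | starting material
4 | (E)-8-phenyloct-2-enal | O=C/C=C/CCCCCc1ccccc1 | intermediate
5 | tert-butyl acetoacetate | CC(=O)CC(=O)OC(C)(C)C | starting material
6 | tert-butyl (3R)-2-acetyl-5-oxo-3-(5-phenylpentyl)pentanoate (C2 epimers) | CC(=O)C(C(=O)OC(C)(C)C)[C@H](CCCCCc1ccccc1)CC=O | intermediate
7 | tert-butyl (6R)-4-hydroxy-2-oxo-6-(5-phenylpentyl)cyclohexane-1-carboxylate (C1 and C4 epimers) | O=C1CC(O)C[C@@H](CCCCCc2ccccc2)C1C(=O)OC(C)(C)C | intermediate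
8 | tert-butyl (6R)-2-oxo-6-(5-phenylpentyl)cyclohex-3-ene-1-carboxylate (C1 epimers) | O=C1C=CC[C@@H](CCCCCc2ccccc2)C1C(=O)OC(C)(C)C | intermediate
9 | (5R)-5-(5-phenylpentyl)cyclohex-2-en-1-one | O=C1C=CC[C@@H](CCCCCc2ccccc2)C1 | intermediate
10 | methoxyacetyl chloride | COCC(=O)Cl | starting material
11 | N,O-dimethylhydroxylamine hydrochloride | CNOC.Cl | starting material
12 | N,2-dimethoxy-N-methylacetamide | COCC(=O)N(C)OC | intermediate
13 | (5R)-6-(2-methoxyacetyl)-5-(5-phenylpentyl)cyclohex-2-en-1-one (C6 epimers, largely enolised) | O=C1C=CC[C@@H](CCCCCc2ccccc2)C1C(=O)COC | intermediate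
14 | N-methoxy-N-methylacetamide | CC(=O)N(C)OC | starting material
15 | (5R)-6-(2-methoxy-3-oxobutanoyl)-5-(5-phenylpentyl)cyclohex-2-en-1-one (tautomers) | O=C1C=CC[C@@H](CCCCCc2ccccc2)C1C(=O)C(OC)C(C)=O | intermediate
16 | (5R)-3-methoxy-2-methyl-5-(5-phenylpentyl)-5,6-dihydro-4H-chromen-4-one | CC1=C(OC)C(=O)C2=C(O1)C=CC[C@H]2CCCCCc1ccccc1 | intermediate
17 | (5R)-3-methoxy-2-methyl-5-(5-phenylpentyl)-5,6,7,8-tetrahydro-4H-chromen-4-one | CC1=C(OC)C(=O)C2=C(O1)CCC[C@H]2CCCCCc1ccccc1 | intermediate
18 | (5R)-3,4-dimethoxy-2-methyl-5-(5-phenylpentyl)-5,6,7,8-tetrahydrochromenylium trifluoromethanesulfonate | COc1c(OC)c(C)[o+]c2c1[C@H](CCCCCc1ccccc1)CCC2.[O-]S(=O)(=O)C(F)(F)F | intermediate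
19 | (5R)-3,4-dimethoxy-2-methyl-5-(5-phenylpentyl)-5,6,7,8-tetrahydroquinoline | COc1c(OC)c(C)nc2c1[C@H](CCCCCc1ccccc1)CCC2 | intermediate
20 | (5R)-3,4-dimethoxy-2-methyl-5-(5-phenylpentyl)-5,6,7,8-tetrahydroquinoline 1-oxide | COc1c(OC)c(C)[n+]([O-])c2c1[C@H](CCCCCc1ccccc1)CCC2 | target

## Step count and least certain steps

Total step count: 10. Longest linear sequence: 9 steps (steps 1–4 and 6–10); step 5 is a one-step side branch.

**Step 3 (key step).** The Michael addition is reversible, so slow ring closure would let the adduct revert and re-add and erode the enantiomeric purity. Facial discrimination on an iminium ion with a flexible alkyl chain may also be incomplete, and dehydration of the aldol may stall under acid mild enough for the tert-butyl ester. The fallback closes the ring by olefination instead of aldol condensation and sets out from 4. The same iminium-catalysed addition is run with ethyl 4-(diethoxyphosphoryl)-3-oxobutanoate (CCOC(=O)CC(=O)CP(=O)(OCC)OCC) and gives ethyl (3R)-2-[2-(diethoxyphosphoryl)acetyl]-5-oxo-3-(5-phenylpentyl)pentanoate F1. Addition of Cs2CO3 triggers a fast, irreversible intramolecular Horner–Wadsworth–Emmons reaction to ethyl (6R)-2-oxo-6-(5-phenylpentyl)cyclohex-3-ene-1-carboxylate F2. Krapcho dealkoxycarbonylation of F2 (LiCl, wet DMSO, 140 °C) comes back to the route at 9.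

**Step 7.** The second deprotonation may take place at the γ-carbon C6 through the enone rather than at C3, the dianion may be acylated on oxygen, or the enone may suffer conjugate addition. The fallback avoids the dianion and sets out from 13. Heating with N,N-dimethylacetamide dimethyl acetal (CC(OC)(OC)N(C)C) in toluene condenses the only available methylene group, C3, and gives (5R)-6-[3-(dimethylamino)-2-methoxybut-2-enoyl]-5-(5-phenylpentyl)cyclohex-2-en-1-one F3. Warming F3 in acetic acid closes the ring by addition of the enol oxygen and loss of the amine, and comes back to the route at 16.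

**Step 6.** Proton transfer from product to unreacted enolate, slow addition of the hindered secondary enolate carbon to the amide, or conjugate self-addition of the enolate to 9 may cut the conversion. The fallback uses the thermodynamic acidity of the β-keto ester instead of a kinetic enolate and sets out from 8. The magnesium chelate of 8 (MgCl2, Et3N, MeCN, 0 °C → rt) is C-acylated with 10 to tert-butyl (6R)-1-(2-methoxyacetyl)-2-oxo-6-(5-phenylpentyl)cyclohex-3-ene-1-carboxylate F4. Treatment of F4 with CF3CO2H in CH2Cl2 removes the ester with decarboxylation and comes back to the route at 13. The cost is the formation of a quaternary carbon, where O-acylation may compete.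

**Step 9.** Ammonia may attack C4 with displacement of the methoxy group, or the salt may be demethylated back to 17. The fallback introduces nitrogen before the C4 oxygen is methylated and sets out from 17.
- Aqueous NH3 in EtOH at 120 °C in a sealed tube gives the pyridone (5R)-3-methoxy-2-methyl-5-(5-phenylpentyl)-5,6,7,8-tetrahydroquinolin-4(1H)-one F5.
- POCl3 converts F5 into (5R)-4-chloro-3-methoxy-2-methyl-5-(5-phenylpentyl)-5,6,7,8-tetrahydroquinoline F6.
- 3-Chloroperoxybenzoic acid oxidises F6 to (5R)-4-chloro-3-methoxy-2-methyl-5-(5-phenylpentyl)-5,6,7,8-tetrahydroquinoline 1-oxide F7.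
- The N-oxide activates the chloride of F7 for displacement by NaOMe in MeOH, which comes back to the route at 20.

## Further compounds

F1 | step 3 | ethyl (3R)-2-[2-(diethoxyphosphoryl)acetyl]-5-oxo-3-(5-phenylpentyl)pentanoate | CCOC(=O)C(C(=O)CP(=O)(OCC)OCC)[C@H](CCCCCc1ccccc1)CC=O
F2 | step 3 | ethyl (6R)-2-oxo-6-(5-phenylpentyl)cyclohex-3-ene-1-carboxylate | O=C1C=CC[C@@H](CCCCCc2ccccc2)C1C(=O)OCC
F3 | step 7 | (5R)-6-[3-(dimethylamino)-2-methoxybut-2-enoyl]-5-(5-phenylpentyl)cyclohex-2-en-1-one (alkene isomers) | O=C1C=CC[C@@H](CCCCCc2ccccc2)C1C(=O)C(OC)=C(C)N(C)C
F4 | step 6 | tert-butyl (6R)-1-(2-methoxyacetyl)-2-oxo-6-(5-phenylpentyl)cyclohex-3-ene-1-carboxylate (C1 epimers) | O=C1C=CC[C@@H](CCCCCc2ccccc2)C1(C(=O)COC)C(=O)OC(C)(C)C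
F5 | step 9 | (5R)-3-methoxy-2-methyl-5-(5-phenylpentyl)-5,6,7,8-tetrahydroquinolin-4(1H)-one | COc1c(C)[nH]c2c(c1=O)[C@H](CCCCCc1ccccc1)CCC2
F6 | step 9 | (5R)-4-chloro-3-methoxy-2-methyl-5-(5-phenylpentyl)-5,6,7,8-tetrahydroquinoline | Clc1c(OC)c(C)nc2c1[C@H](CCCCCc1ccccc1)CCC2
F7 | step 9 | (5R)-4-chloro-3-methoxy-2-methyl-5-(5-phenylpentyl)-5,6,7,8-tetrahydroquinoline 1-oxide | Clc1c(OC)c(C)[n+]([O-])c2c1[C@H](CCCCCc1ccccc1)CCC2
A1 | alternative 1 | (5R)-2-methyl-5-(5-phenylpentyl)-5,6,7,8-tetrahydroquinolin-3-ol | Cc1nc2CCC[C@@H](CCCCCc3ccccc3)c2cc1O
A2 | alternative 1 | 5-ethoxy-4-methyl-2-[(4R)-4-(5-phenylpentyl)hex-5-en-1-yl]-1,3-oxazole | CCOc1oc(CCC[C@@H](CCCCCc2ccccc2)C=C)nc1C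
A3 | alternative 2 | (5R)-5-allyl-3,4-dimethoxy-2-methyl-5,6-dihydroquinoline | COc1c(OC)c(C)nc2c1[C@H](CC=C)CC=C2
A4 | alternative 2 | 3-(hepta-1,6-dien-4-yl)-4,5-dimethoxy-6-methyl-2-vinylpyridine | COc1c(OC)c(C)nc(C=C)c1C(CC=C)CC=C
A5 | alternative 2 | Mo(N-2,6-iPr2C6H3)(CHCMe2Ph)(3,3'-di-tert-butyl-5,5',6,6'-tetramethylbiphenyl-2,2'-diolate), single atropisomer | CC(C)c1cccc(C(C)C)c1N=[Mo]2(=CC(C)(C)c1ccccc1)Oc1c(C(C)(C)C)cc(C)c(C)c1-c1c(C)c(C)cc(C(C)(C)C)c1O2
A6 | alternative 3 | (5S)-3,4-dimethoxy-2-methyl-6,6-bis(phenylsulfonyl)-5-vinyl-5,6,7,8-tetrahydroquinoline | COc1c(OC)c(C)nc2c1[C@H](C=C)C(S(=O)(=O)c1ccccc1)(S(=O)(=O)c1ccccc1)CC2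
A7 | alternative 3 | methyl (2E)-3-{2-[3,3-bis(phenylsulfonyl)propyl]-4,5-dimethoxy-6-methylpyridin-3-yl}prop-2-en-1-yl carbonate | COC(=O)OC/C=C/c1c(OC)c(OC)c(C)nc1CCC(S(=O)(=O)c1ccccc1)S(=O)(=O)c1ccccc1
A8 | alternative 3 | [Ir(cod)Cl]2, di-μ-chlorobis(1,5-cyclooctadiene)diiridium | C1=CCCC=CCC1.C1=CCCC=CCC1.[Cl-].[Cl-].[Ir+].[Ir+]
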